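**Plan**
- Retrosynthesis: the C6 configuration is left to a final equilibration. The ring C4=C5 bond is cut first (ring-closing metathesis), then the O1–C6 peroxyketal bond (hydroperoxide + vinyl ketal), then the C3–O2 bond (propargylic sulfonate + masked hydrogen peroxide).
- Forward: a C19 vinyl ketal is built from heptadecanoic acid. The C5 chain is assembled from 3-silyloxypropanal and trimethylsilylacetylene, receives its peroxide by SN2, is taken to the methyl ester and is joined through O1–C6. The only ring closes last.
- Enabling feature: in the 1,2-dioxine ring (O1, O2, C3, C4, C5, C6) the cis C4=C5 bond sits between the two peroxide-bearing carbons C3 and C6. Each can therefore carry a vinyl group, and the alkene itself is the ring-closing bond.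
- Stereochemistry: C3 comes from a Noyori transfer hydrogenation (R), inverted to S by the peroxide displacement. C6 is sorted by acid equilibration in methanol and separation of the (3S,6R) epimer.

Key step: step 18

Assumption: the (R,R)-TsDPEN ruthenium catalyst is taken to give the (R)-carbinol from the silylated ynone, by analogy with other ynones; were the sense opposite, the (S,S)-catalyst would be used.
Assumption: neither C6 epimer is expected to be strongly favoured at equilibrium, so step 19 is planned with recycling of the unwanted epimer.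

**Route**

Step 1
Reactants: 1 heptadecanoic acid
Product: 3 N-methoxy-N-methylheptadecanamide, via acyl imidazole 2 (not isolated)
Conditions: CDI, CH2Cl2, rt; then MeNH(OMe)·HCl, rt
Reagents that add atoms: N,O-dimethylhydroxylamine hydrochloride, CNOC.Cl
Why: Amide coupling through CDI activation: the acyl imidazole is aminolysed by N,O-dimethylhydroxylamine to the Weinreb amide, and no stereocentre is involved.

Step 2
Reactants: 3 N-methoxy-N-methylheptadecanamide; 4 vinylmagnesium bromide
Product: 6 nonadec-1-en-3-one, via magnesium hemiaminal chelate 5 (not isolated)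
Conditions: THF, 0 °C; cannulated into cold 2 M HCl
Reagents that add atoms: none
Why: Weinreb ketone synthesis: the five-membered magnesium chelate holds the tetrahedral adduct until work-up so that one vinyl group is delivered, and the inverse acidic quench protonates the released N,O-dimethylhydroxylamine before it can add to the enone.

Step 3
Reactants: 6 nonadec-1-en-3-one
Product: 8 1-bromo-3,3-dimethoxynonadecane, via 1-bromononadecan-3-one 7 (not isolated)
Conditions: HBr (gas), CH2Cl2, 0 °C; then HC(OMe)3, MeOH, TsOH·H2O (cat.), rt; Et3N quench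
Reagents that add atoms: hydrogen bromide, Br; trimethyl orthoformate, COC(OC)OC; methanol, CO
Why: Conjugate hydrobromination followed by orthoformate-driven ketalisation: masking C1 as the bromide removes the enone, whose direct ketalisation would suffer conjugate addition of methanol, and the saturated ketone then forms its dimethyl ketal normally.

Step 4
Reactants: 8 1-bromo-3,3-dimethoxynonadecane
Product: 9 3,3-dimethoxynonadec-1-ene
Conditions: KOtBu, THF, 0 °C to rt
Reagents that add atoms: none
Why: E2 dehydrobromination with a hindered alkoxide, the usual way from 2-bromoethyl ketals to vinyl ketals: the ketal is inert to base and the only β-hydrogens are on C2, so only the terminal alkene can form.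

Step 5
Reactants: 10 2,3-dimethylbut-2-ene
Product: 11 2-hydroperoxy-2-methoxypropane (2-methoxyprop-2-yl hydroperoxide)
Conditions: O3, CH2Cl2/MeOH, −78 °C; N2 purge
Reagents that add atoms: ozone, [O-][O+]=O; methanol, CO
Why: Ozonolysis in a participating solvent (Criegee mechanism): methanol intercepts the oxidised half of the cleaved symmetrical alkene as the α-methoxy hydroperoxide while the other half leaves as acetone, which gives a masked hydrogen peroxide that can be alkylated once only.

Step 6
Reactants: 12 ethynyltrimethylsilane; 13 3-[(tert-butyldimethylsilyl)oxy]propanal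
Product: 15 rac-5-[(tert-butyldimethylsilyl)oxy]-1-(trimethylsilyl)pent-1-yn-3-ol, via lithium (trimethylsilyl)acetylide 14 (not isolated)
Conditions: n-BuLi, THF, −78 °C; then 13; aq. NH4Cl
Reagents that add atoms: none
Why: 1,2-Addition of a lithium acetylide to an aldehyde: the acetylide adds to the unhindered aldehyde at low temperature faster than it enolises it, and the racemic carbinol is of no consequence because the next step removes the stereocentre.

Step 7
Reactants: 15 rac-5-[(tert-butyldimethylsilyl)oxy]-1-(trimethylsilyl)pent-1-yn-3-ol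
Product: 16 5-[(tert-butyldimethylsilyl)oxy]-1-(trimethylsilyl)pent-1-yn-3-one
Conditions: MnO2 (activated), CH2Cl2, rt
Reagents that add atoms: none
Why: Oxidation of a propargylic alcohol with activated MnO2, a neutral heterogeneous oxidant that leaves both silyl groups and the elimination-prone β-silyloxy ketone untouched.

Step 8
Reactants: 16 5-[(tert-butyldimethylsilyl)oxy]-1-(trimethylsilyl)pent-1-yn-3-one
Product: 17 (3R)-5-[(tert-butyldimethylsilyl)oxy]-1-(trimethylsilyl)pent-1-yn-3-ol
Conditions: Ru[(R,R)-TsDPEN](p-cymene) (1 mol %), i-PrOH, rt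
Reagents that add atoms: none
Why: Noyori asymmetric transfer hydrogenation of an ynone: the (R,R)-configured ruthenium amido complex passes hydride and proton to the carbonyl through a six-membered transition state in which the alkyne takes the place usually held by an aryl group, which sets C3 as R, and the base-free medium spares the triple bond and the β-silyloxy group.

Step 9
Reactants: 17 (3R)-5-[(tert-butyldimethylsilyl)oxy]-1-(trimethylsilyl)pent-1-yn-3-ol
Product: 18 (3R)-5-[(tert-butyldimethylsilyl)oxy]pent-1-yn-3-ol
Conditions: K2CO3, MeOH, 0 °C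
Reagents that add atoms: none
Why: Protodesilylation of an alkynylsilane by methoxide: only the C(sp)–Si bond is cleaved, the primary silyl ether and the carbinol centre being stable to these mild conditions.

Step 10
Reactants: 18 (3R)-5-[(tert-butyldimethylsilyl)oxy]pent-1-yn-3-ol
Product: 19 (3R)-5-[(tert-butyldimethylsilyl)oxy]pent-1-yn-3-yl methanesulfonate
Conditions: MsCl, Et3N, CH2Cl2, −20 to 0 °C
Reagents that add atoms: methanesulfonyl chloride, CS(=O)(=O)Cl
Why: Mesylation of a secondary alcohol: the C–O bond is not touched, so C3 stays R, and the propargylic mesylate is stable enough to be used without chromatography.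

Step 11
Reactants: 19 (3R)-5-[(tert-butyldimethylsilyl)oxy]pent-1-yn-3-yl methanesulfonate; 11 2-hydroperoxy-2-methoxypropane
Product: 20 tert-butyl({(3S)-3-[(2-methoxypropan-2-yl)peroxy]pent-4-yn-1-yl}oxy)dimethylsilane
Conditions: 11 (2 equiv), CsOH·H2O (1.5 equiv), DMF, 0 °C
Reagents that add atoms: none
Why: SN2 displacement of a secondary sulfonate by a hydroperoxide anion: the caesium peroxide, an α-effect nucleophile of low basicity kept in excess over the hydroxide, attacks the activated propargylic carbon from the back, so C3 is inverted from R to S, and the alkyne offers heteroatom nucleophiles no easy SN2′ path.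

Step 12
Reactants: 20 tert-butyl({(3S)-3-[(2-methoxypropan-2-yl)peroxy]pent-4-yn-1-yl}oxy)dimethylsilane
Product: 21 tert-butyl({(3S)-3-[(2-methoxypropan-2-yl)peroxy]pent-4-en-1-yl}oxy)dimethylsilane
Conditions: H2 (1 atm), Lindlar catalyst (Pd/CaCO3, Pb(OAc)2-poisoned), quinoline, EtOAc, 0 °C to rt
Reagents that add atoms: none
Why: Lindlar semihydrogenation of a terminal alkyne: on lead- and quinoline-poisoned palladium the alkyne is reduced to the alkene and desorbs, and the peroxyketal O–O bond, which unpoisoned palladium would cleave, is expected to survive one equivalent of hydrogen at ambient pressure, with C3 untouched.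

Step 13
Reactants: 21 tert-butyl({(3S)-3-[(2-methoxypropan-2-yl)peroxy]pent-4-en-1-yl}oxy)dimethylsilane
Product: 22 (3S)-3-[(2-methoxypropan-2-yl)peroxy]pent-4-en-1-ol
Conditions: Bu4NF/AcOH (1:1), THF, 0 °C to rt
Reagents that add atoms: none
Why: Fluoride-mediated silyl ether cleavage buffered with acetic acid: the medium is neither acidic enough to hydrolyse the monoperoxyketal nor basic enough for Kornblum–DeLaMare fragmentation at the allylic C3–H.

Step 14
Reactants: 22 (3S)-3-[(2-methoxypropan-2-yl)peroxy]pent-4-en-1-ol
Product: 24 (3S)-3-[(2-methoxypropan-2-yl)peroxy]pent-4-enoic acid, via aldehyde 23 (not isolated)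
Conditions: TEMPO (20 mol %), PhI(OAc)2 (2.2 equiv), MeCN/aq. pH 7 phosphate buffer, 0 °C to rt
Reagents that add atoms: water, O
Why: Oxoammonium-catalysed (TEMPO/PhI(OAc)2) oxidation of a primary alcohol to the acid via the aldehyde hydrate: the buffered, metal-free medium leaves the peroxide, the terminal alkene and the acid-labile peroxyketal intact and is not basic enough to eliminate the β-peroxy group.

Step 15
Reactants: 24 (3S)-3-[(2-methoxypropan-2-yl)peroxy]pent-4-enoic acid
Product: 25 methyl (3S)-3-[(2-methoxypropan-2-yl)peroxy]pent-4-enoate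
Conditions: Me3SiCHN2, PhMe/MeOH (4:1), 0 °C
Reagents that add atoms: (trimethylsilyl)diazomethane, C[Si](C)(C)C=[N+]=[N-]
Why: Methyl ester formation with (trimethylsilyl)diazomethane in methanol, an O-alkylation of the acid under neutral conditions that avoids both the acid that would unmask the peroxide and the base that would eliminate it.

Step 16
Reactants: 25 methyl (3S)-3-[(2-methoxypropan-2-yl)peroxy]pent-4-enoate
Product: 26 methyl (3S)-3-hydroperoxypent-4-enoate
Conditions: AcOH/THF/H2O (4:2:1), rt
Reagents that add atoms: none
Why: Acid-catalysed hydrolysis of the 2-methoxyprop-2-yl monoperoxyketal (ketal hydrolysis): the ketal carbon leaves as acetone and methanol and the secondary hydroperoxide is freed without touching the C3–O bond, so the S configuration is kept.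

Step 17
Reactants: 26 methyl (3S)-3-hydroperoxypent-4-enoate; 9 3,3-dimethoxynonadec-1-ene
Product: 27 methyl (3S)-3-[(3-methoxynonadec-1-en-3-yl)peroxy]pent-4-enoate (both epimers at the peroxyketal carbon)
Conditions: 9 (1.5 equiv), PPTS (10 mol %), 5 Å MS, CH2Cl2, 0 °C to rt
Reagents that add atoms: none
Why: Acid-catalysed transketalisation (peroxyketal exchange): PPTS ionises the ketal to a methoxy-stabilised oxocarbenium ion that the hydroperoxide captures at the oxygen-bearing carbon while the sieves take up methanol, the new peroxyketal centre (later C6) forming without control and both epimers being carried on with C3 unaffected.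

Step 18
Reactants: 27 methyl (3S)-3-[(3-methoxynonadec-1-en-3-yl)peroxy]pent-4-enoate
Product: 28 methyl 2-[(3S)-6-hexadecyl-6-methoxy-3,6-dihydro-1,2-dioxin-3-yl]acetate (both C6 epimers)
Conditions: second-generation Grubbs catalyst RuCl2(=CHPh)(H2IMes)(PCy3) (10 mol %), CH2Cl2 (0.005 M), 40 °C
Reagents that add atoms: none
Why: Ring-closing olefin metathesis: the ruthenium benzylidene exchanges onto the less hindered C3 vinyl group, the new alkylidene adds to the C6 vinyl group through a ruthenacyclobutane, and cycloreversion releases the ring, ethylene leaving on turnover. The closest known reaction types are ring-closing metathesis of 1,7-dienes with two allylic heteroatom substituents to six-membered allylic heterocycles (vinyl groups on ketal carbons included) and ruthenium-catalysed cross-metathesis of allylic peroxides. The one ring, the 1,2-dioxine, is closed by forming its endocyclic C4=C5 bond from a 1,7-diene whose tether is C3–O2–O1–C6, and a six-membered ring can hold only the cis alkene. No stereocentre is created: C3 is carried in from step 11 and C6 stays a mixture. The step needs the carbene to react with the two terminal alkenes and not with the O–O bond or the acid-labile allylic peroxyketal, which the neutral, non-basic medium and gentle warming are meant to secure, while high dilution and loss of ethylene favour closure over dimerisation despite the slow addition at the quaternary allylic C6.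

Step 19
Reactants: 28 methyl 2-[(3S)-6-hexadecyl-6-methoxy-3,6-dihydro-1,2-dioxin-3-yl]acetate (both C6 epimers)
Product: 29 methyl 2-[(3S,6R)-6-hexadecyl-6-methoxy-3,6-dihydro-1,2-dioxin-3-yl]acetate
Conditions: CSA (cat.), MeOH, 0 °C to rt; NaHCO3; chromatography, 6S epimer recycled
Reagents that add atoms: methanol, CO
Why: Acid-catalysed ketal exchange under thermodynamic control: reversible loss of methanol from C6 gives a ring peroxycarbenium ion that methanol recaptures on either face, so the C6 epimers interconvert while C3 is untouched, and the (3S,6R) epimer is isolated by chromatography while the 6S epimer is returned to the same conditions.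

**Compound list**
1 | heptadecanoic acid | CCCCCCCCCCCCCCCCC(=O)O | starting material
2 | 1-(1H-imidazol-1-yl)heptadecan-1-one (acyl imidazole) | CCCCCCCCCCCCCCCCC(=O)n1ccnc1 | intermediate
3 | N-methoxy-N-methylheptadecanamide | CCCCCCCCCCCCCCCCC(=O)N(C)OC | intermediate
4 | vinylmagnesium bromide | C=C[Mg]Br | starting material
5 | bromomagnesium 3-[methoxy(methyl)amino]nonadec-1-en-3-olate (magnesium hemiaminal chelate) | CCCCCCCCCCCCCCCCC(O[Mg]Br)(C=C)N(C)OC | intermediate
6 | nonadec-1-en-3-one | CCCCCCCCCCCCCCCCC(=O)C=C | intermediate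
7 | 1-bromononadecan-3-one | CCCCCCCCCCCCCCCCC(=O)CCBr | intermediate
8 | 1-bromo-3,3-dimethoxynonadecane | CCCCCCCCCCCCCCCCC(OC)(OC)CCBr | intermediate
9 | 3,3-dimethoxynonadec-1-ene | CCCCCCCCCCCCCCCCC(OC)(OC)C=C | intermediate
10 | 2,3-dimethylbut-2-ene | CC(C)=C(C)C | starting material
11 | 2-hydroperoxy-2-methoxypropane | COC(C)(C)OO | intermediate
12 | ethynyltrimethylsilane | C[Si](C)(C)C#C | starting material
13 | 3-[(tert-butyldimethylsilyl)oxy]propanal | CC(C)(C)[Si](C)(C)OCCC=O | starting material
14 | lithium (trimethylsilyl)acetylide | C[Si](C)(C)C#C[Li] | intermediate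
15 | rac-5-[(tert-butyldimethylsilyl)oxy]-1-(trimethylsilyl)pent-1-yn-3-ol | CC(C)(C)[Si](C)(C)OCCC(O)C#C[Si](C)(C)C | intermediate
16 | 5-[(tert-butyldimethylsilyl)oxy]-1-(trimethylsilyl)pent-1-yn-3-one | CC(C)(C)[Si](C)(C)OCCC(=O)C#C[Si](C)(C)C | intermediate
17 | (3R)-5-[(tert-butyldimethylsilyl)oxy]-1-(trimethylsilyl)pent-1-yn-3-ol | CC(C)(C)[Si](C)(C)OCC[C@@H](O)C#C[Si](C)(C)C | intermediate
18 | (3R)-5-[(tert-butyldimethylsilyl)oxy]pent-1-yn-3-ol | CC(C)(C)[Si](C)(C)OCC[C@@H](O)C#C | intermediate
19 | (3R)-5-[(tert-butyldimethylsilyl)oxy]pent-1-yn-3-yl methanesulfonate | CC(C)(C)[Si](C)(C)OCC[C@@H](OS(C)(=O)=O)C#C | intermediate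
20 | tert-butyl({(3S)-3-[(2-methoxypropan-2-yl)peroxy]pent-4-yn-1-yl}oxy)dimethylsilane | CC(C)(C)[Si](C)(C)OCC[C@H](OOC(C)(C)OC)C#C | intermediate
21 | tert-butyl({(3S)-3-[(2-methoxypropan-2-yl)peroxy]pent-4-en-1-yl}oxy)dimethylsilane | CC(C)(C)[Si](C)(C)OCC[C@H](OOC(C)(C)OC)C=C | intermediate
22 | (3S)-3-[(2-methoxypropan-2-yl)peroxy]pent-4-en-1-ol | OCC[C@H](OOC(C)(C)OC)C=C | intermediate
23 | (3S)-3-[(2-methoxypropan-2-yl)peroxy]pent-4-enal | O=CC[C@H](OOC(C)(C)OC)C=C | intermediate
24 | (3S)-3-[(2-methoxypropan-2-yl)peroxy]pent-4-enoic acid | OC(=O)C[C@H](OOC(C)(C)OC)C=C | intermediate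
25 | methyl (3S)-3-[(2-methoxypropan-2-yl)peroxy]pent-4-enoate | COC(=O)C[C@H](OOC(C)(C)OC)C=C | intermediate
26 | methyl (3S)-3-hydroperoxypent-4-enoate | COC(=O)C[C@H](OO)C=C | intermediate
27 | methyl (3S)-3-[(3-methoxynonadec-1-en-3-yl)peroxy]pent-4-enoate, both epimers at the peroxyketal carbon | CCCCCCCCCCCCCCCCC(OC)(C=C)OO[C@H](C=C)CC(=O)OC | intermediate
28 | methyl 2-[(3S)-6-hexadecyl-6-methoxy-3,6-dihydro-1,2-dioxin-3-yl]acetate, both C6 epimers | CCCCCCCCCCCCCCCCC1(OC)C=C[C@H](CC(=O)OC)OO1 | intermediate
29 | methyl 2-[(3S,6R)-6-hexadecyl-6-methoxy-3,6-dihydro-1,2-dioxin-3-yl]acetate | CCCCCCCCCCCCCCCC[C@]1(OC)C=C[C@H](CC(=O)OC)OO1 | target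

**Step count**
Total: 19 steps. Longest linear sequence: 14 steps (steps 6 to 19); steps 1 to 4 supply ketal 9 and step 5 supplies hydroperoxide 11.

**Steps most likely to fail**

1. Step 18 (ring-closing metathesis).
 - What may go wrong: the ruthenium carbene, or a ruthenium hydride formed from it, may cleave or isomerise the peroxide-linked diene. The catalyst may also rest at the C3 alkylidene and only dimerise it, because addition to the vinyl group on the quaternary peroxyketal carbon is slow.
 - Fallback: make the C4=C5 bond between two molecules and close the ring through O1–C6 instead. It sets out from 25 and enone 6 and comes back at 28.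
 - Cross-metathesis of 25 with 6 (second-generation Hoveyda–Grubbs catalyst RuCl2(=CH-C6H4-2-OiPr)(H2IMes), CH2Cl2, 40 °C) should give methyl (3S,4E)-3-[(2-methoxypropan-2-yl)peroxy]-6-oxodocos-4-enoate F1.
 - AcOH/THF/H2O then frees methyl (3S,4E)-3-hydroperoxy-6-oxodocos-4-enoate F2.
 - Irradiation (350 nm, MeCN, rt) equilibrates the enone geometry to methyl (3S,4Z)-3-hydroperoxy-6-oxodocos-4-enoate F3.
 - The hydroperoxide of F3 adds to the ketone to give the cyclic hemiperoxyketal methyl 2-[(3S)-6-hexadecyl-6-hydroxy-3,6-dihydro-1,2-dioxin-3-yl]acetate F4.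
 - CSA in methanol converts F4 into 28, which rejoins the route at step 19.

2. Step 11 (peroxide displacement).
 - What may go wrong: elimination across C3–C4 to the conjugated enyne, or base-induced loss of the peroxide, may outpace substitution at the propargylic carbon.
 - Fallback: take the stereocentre from the chiral pool, displace at an α-sulfonyloxy lactone, and derive the vinyl group from the lactone carbonyl. It sets out from hydroperoxide 11 and comes back at 22, so that steps 6 to 10, 12 and 13 are not needed.
 - Commercial (3R)-3-hydroxyoxolan-2-one F5 is converted (Tf2O, 2,6-lutidine, CH2Cl2, −40 °C) into (3R)-2-oxooxolan-3-yl trifluoromethanesulfonate F6.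
 - Displacement by 11 (CsOH·H2O, DMF, −20 °C) with inversion should give (3S)-3-[(2-methoxypropan-2-yl)peroxy]oxolan-2-one F7.
 - i-Bu2AlH (CH2Cl2, −78 °C) reduces it to the lactol (3S)-3-[(2-methoxypropan-2-yl)peroxy]oxolan-2-ol F8.
 - Wittig methylenation (Ph3P=CH2, THF, −78 to 0 °C) opens the lactol to 22.

3. Step 17 (peroxyketal exchange).
 - What may go wrong: the allylic oxocarbenium ion may be captured at its terminal carbon, the ketal may exchange twice, or the acid may consume the hydroperoxide before coupling.
 - Fallback: carry out the exchange on the ketal of the alkynyl ketone, whose propargylic cation offers no reactive conjugate position, and unveil the vinyl group afterwards. It sets out from Weinreb amide 3 and acetylide 14 (coupled with 26) and comes back at 27.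
 - 3 and 14 (THF, −78 to 0 °C) give 1-(trimethylsilyl)nonadec-1-yn-3-one F9.
 - HC(OMe)3/MeOH/TsOH·H2O gives (3,3-dimethoxynonadec-1-yn-1-yl)trimethylsilane F10.
 - K2CO3/MeOH gives 3,3-dimethoxynonadec-1-yne F11.
 - PPTS-catalysed exchange with 26 (5 Å MS, CH2Cl2) gives methyl (3S)-3-[(3-methoxynonadec-1-yn-3-yl)peroxy]pent-4-enoate F12.
 - Lindlar semihydrogenation under the conditions of step 12 gives 27.

Further compounds
F1 | step 18 | methyl (3S,4E)-3-[(2-methoxypropan-2-yl)peroxy]-6-oxodocos-4-enoate | CCCCCCCCCCCCCCCCC(=O)/C=C/[C@H](CC(=O)OC)OOC(C)(C)OC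
F2 | step 18 | methyl (3S,4E)-3-hydroperoxy-6-oxodocos-4-enoate | CCCCCCCCCCCCCCCCC(=O)/C=C/[C@H](CC(=O)OC)OO
F3 | step 18 | methyl (3S,4Z)-3-hydroperoxy-6-oxodocos-4-enoate | CCCCCCCCCCCCCCCCC(=O)/C=C\[C@H](CC(=O)OC)OO
F4 | step 18 | methyl 2-[(3S)-6-hexadecyl-6-hydroxy-3,6-dihydro-1,2-dioxin-3-yl]acetate | CCCCCCCCCCCCCCCCC1(O)C=C[C@H](CC(=O)OC)OO1
F5 | step 11 | (3R)-3-hydroxyoxolan-2-one | O[C@@H]1CCOC1=O
F6 | step 11 | (3R)-2-oxooxolan-3-yl trifluoromethanesulfonate | O=S(=O)(O[C@@H]1CCOC1=O)C(F)(F)F
F7 | step 11 | (3S)-3-[(2-methoxypropan-2-yl)peroxy]oxolan-2-one | COC(C)(C)OO[C@H]1CCOC1=O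
F8 | step 11 | (3S)-3-[(2-methoxypropan-2-yl)peroxy]oxolan-2-ol | COC(C)(C)OO[C@H]1CCOC1O
F9 | step 17 | 1-(trimethylsilyl)nonadec-1-yn-3-one | CCCCCCCCCCCCCCCCC(=O)C#C[Si](C)(C)C
F10 | step 17 | (3,3-dimethoxynonadec-1-yn-1-yl)trimethylsilane | CCCCCCCCCCCCCCCCC(OC)(OC)C#C[Si](C)(C)C
F11 | step 17 | 3,3-dimethoxynonadec-1-yne | CCCCCCCCCCCCCCCCC(OC)(OC)C#C
F12 | step 17 | methyl (3S)-3-[(3-methoxynonadec-1-yn-3-yl)peroxy]pent-4-enoate | CCCCCCCCCCCCCCCCC(OC)(C#C)OO[C@H](C=C)CC(=O)OC
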